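## Retrosynthetic overview

1. The target is disconnected at the C10–O bond: it comes from jaeschkeanadiol 6-O-(4-methoxybenzoate) by a late, direct allylic C–H hydroxylation, the only step that sets C10.
2. That ester comes from jaeschkeanadiol by acylation of the secondary OH; jaeschkeanadiol comes from a bicyclic hydroxy ketone and an isopropyl nucleophile (sets C4).
3. The seven-membered ring is formed second, by ring-closing metathesis of an allyl and a methallyl arm on a cyclopentanone.
4. The five-membered ring is present from the start (3-ethoxycyclopentenone). Enantioselective methyl conjugate addition to 3-allylcyclopentenone with anti-aldol trapping by 3-methylbut-3-enal sets C1, C5 and C6.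

Assumption: daucane numbering is used in the text (C1 quaternary methyl carbon, C4 isopropyl carbinol, C5 ring-fusion CH, C6 ester carbon, C8=C9 alkene, C10 allylic carbinol), and α means the face opposite the C1 methyl.

## Route

Step 1
Reactants: 1 3-ethoxycyclopent-2-en-1-one; 2 allylmagnesium bromide
Product: 4 3-(prop-2-en-1-yl)cyclopent-2-en-1-one, via 1-allyl-3-ethoxycyclopent-2-en-1-ol 3 (not isolated)
Conditions: 2 (1.2 equiv), THF, 0 °C; then 1 M HCl, 0 °C, 15 min
Reagents that add atoms: allylmagnesium bromide C=CC[Mg]Br; water O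
Why: 1,2-addition to the vinylogous ester followed by acid hydrolysis with carbonyl transposition (Stork–Danheiser sequence) gives the 3-substituted enone; no stereocentre is formed, and brief cold acid keeps the skipped diene out of conjugation.

Step 2
Reactants: 5 3-methylbut-3-en-1-ol
Product: 6 3-methylbut-3-enal
Conditions: Dess–Martin periodinane (1.1 equiv), CH2Cl2, 0 °C to rt; used at once as a cold solution
Reagents that add atoms: none
Why: Dess–Martin oxidation is non-basic, so the β,γ-unsaturated aldehyde forms without isomerisation to the conjugated enal.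

Step 3
Reactants: 4 3-(prop-2-en-1-yl)cyclopent-2-en-1-one; 7 trimethylaluminium; 6 3-methylbut-3-enal
Product: 9 (2S,3R)-2-[(1S)-1-hydroxy-3-methylbut-3-en-1-yl]-3-methyl-3-(prop-2-en-1-yl)cyclopentan-1-one, via aluminium enolate 8 (not isolated)
Conditions: Me3Al (1.5 equiv), Cu(OTf)2 (5 mol%), chiral sulfonate-bearing NHC ligand (5 mol%, enantiomer giving 3R), THF, −78 °C; then 6 (1.5 equiv), −78 to −40 °C
Reagents that add atoms: trimethylaluminium C[Al](C)C; 3-methylbut-3-enal CC(=C)CC=O
Why: Copper–NHC-catalysed enantioselective conjugate addition of Me3Al to a β-substituted cyclopentenone sets the quaternary carbon (3R); the regiodefined cyclic E-enolate then adds to the aldehyde through a closed Zimmerman–Traxler transition state on the face anti to the larger allyl group, giving the 2,3-trans anti-aldol (2S, carbinol S).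

Step 4
Reactants: 9 (2S,3R)-2-[(1S)-1-hydroxy-3-methylbut-3-en-1-yl]-3-methyl-3-(prop-2-en-1-yl)cyclopentan-1-one
Product: 10 (3aR,8S,8aS)-8-hydroxy-3a,6-dimethyl-3,3a,4,7,8,8a-hexahydroazulen-1(2H)-one
Conditions: second-generation Grubbs catalyst (5 mol%), CH2Cl2 (5 mM), 40 °C
Reagents that add atoms: none
Why: Ring-closing metathesis of the allyl and methallyl arms, which sit trans on the ring, closes the trisubstituted cycloheptene as the trans-fused hydroazulenone with loss of ethylene; no stereocentre is touched.

Step 5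
Reactants: 10 (3aR,8S,8aS)-8-hydroxy-3a,6-dimethyl-3,3a,4,7,8,8a-hexahydroazulen-1(2H)-one; 11 isopropylmagnesium chloride
Product: 12 jaeschkeanadiol, (3R,3aS,4S,8aR)-6,8a-dimethyl-3-(propan-2-yl)-1,2,3,3a,4,5,8,8a-octahydroazulene-3,4-diol
Conditions: i-PrMgCl (3.5 equiv), LaCl3·2LiCl (30 mol%), THF, −20 to 0 °C
Reagents that add atoms: isopropylmagnesium chloride CC(C)[Mg]Cl
Why: Lanthanide-promoted Grignard 1,2-addition (suppressing enolisation and retro-aldol) delivers isopropyl to the α face of the cyclopentanone, anti to the adjacent C5–C6 bond and the angular methyl, so the tertiary OH is β (3R).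

Step 6
Reactants: 12 jaeschkeanadiol; 13 4-methoxybenzoyl chloride
Product: 14 (3R,3aS,4S,8aR)-3-hydroxy-6,8a-dimethyl-3-(propan-2-yl)-1,2,3,3a,4,5,8,8a-octahydroazulen-4-yl 4-methoxybenzoate
Conditions: 13 (1.3 equiv), pyridine, DMAP (10 mol%), CH2Cl2, 0 °C to rt
Reagents that add atoms: 4-methoxybenzoyl chloride COc1ccc(C(=O)Cl)cc1
Why: DMAP-catalysed O-acylation takes only the secondary C6 hydroxyl, the hindered tertiary C4 hydroxyl being inert; no stereocentre changes.

Step 7
Reactants: 14 (3R,3aS,4S,8aR)-3-hydroxy-6,8a-dimethyl-3-(propan-2-yl)-1,2,3,3a,4,5,8,8a-octahydroazulen-4-yl 4-methoxybenzoate; 15 N-hydroxyphthalimide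
Product: 17 (3R,3aS,4S,8R,8aS)-3,8-dihydroxy-6,8a-dimethyl-3-(propan-2-yl)-1,2,3,3a,4,5,8,8a-octahydroazulen-4-yl 4-methoxybenzoate (target), via N-alkoxyphthalimide 16 (not isolated)
Conditions: 15 (2.5 equiv), PhI(OAc)2 (1.3 equiv, added over 4 h), degassed MeCN, 50 °C, dark; then Zn dust, AcOH, 40 °C, same flask
Reagents that add atoms: N-hydroxyphthalimide O=C1c2ccccc2C(=O)N1O
Why: Proposed new method: a site- and face-selective N-oxyl radical-relay allylic C–H hydroxylation of a trisubstituted ring alkene used as the limiting reagent, in which phthalimide-N-oxyl (from 15 and PhI(OAc)2) abstracts the pseudoaxial 10α-hydrogen (the C7 hydrogens are deactivated by the neighbouring acyloxy carbon, the C14 methyl hydrogens are primary), a second N-oxyl couples with the allyl radical at its secondary terminus C10 on the α face anti to the axial C1 methyl (no cation forms, so the 4-OH cannot close an ether), and Zn/AcOH cleaves the N–O bond to the 10α-alcohol (8R); closest known reaction type: oxidant-mediated dehydrogenative C–O coupling of N-hydroxyphthalimide with simple cycloalkenes used in excess, and N-oxyl-mediated C7 oxidation of 5-ene steroids.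

## Compound list

1 | 3-ethoxycyclopent-2-en-1-one | CCOC1=CC(=O)CC1 | starting material
2 | allylmagnesium bromide | C=CC[Mg]Br | starting material
3 | 1-allyl-3-ethoxycyclopent-2-en-1-ol (racemic; present as its bromomagnesium alkoxide before acidification) | CCOC1=CC(O)(CC=C)CC1 | intermediate
4 | 3-(prop-2-en-1-yl)cyclopent-2-en-1-one | C=CCC1=CC(=O)CC1 | intermediate
5 | 3-methylbut-3-en-1-ol | CC(=C)CCO | starting material
6 | 3-methylbut-3-enal | CC(=C)CC=O | intermediate
7 | trimethylaluminium | C[Al](C)C | starting material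
8 | dimethylaluminium (3R)-3-methyl-3-(prop-2-en-1-yl)cyclopent-1-en-1-olate | C=CC[C@@]1(C)CCC(O[Al](C)C)=C1 | intermediate
9 | (2S,3R)-2-[(1S)-1-hydroxy-3-methylbut-3-en-1-yl]-3-methyl-3-(prop-2-en-1-yl)cyclopentan-1-one | C=CC[C@@]1(C)CCC(=O)[C@@H]1[C@@H](O)CC(C)=C | intermediate
10 | (3aR,8S,8aS)-8-hydroxy-3a,6-dimethyl-3,3a,4,7,8,8a-hexahydroazulen-1(2H)-one (trans-fused) | O[C@H]1CC(C)=CC[C@@]2(C)CCC(=O)[C@H]12 | intermediate
11 | isopropylmagnesium chloride | CC(C)[Mg]Cl | starting material
12 | jaeschkeanadiol, (3R,3aS,4S,8aR)-6,8a-dimethyl-3-(propan-2-yl)-1,2,3,3a,4,5,8,8a-octahydroazulene-3,4-diol | O[C@H]1CC(C)=CC[C@@]2(C)CC[C@@](O)(C(C)C)[C@H]12 | intermediate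
13 | 4-methoxybenzoyl chloride | COc1ccc(C(=O)Cl)cc1 | starting material
14 | (3R,3aS,4S,8aR)-3-hydroxy-6,8a-dimethyl-3-(propan-2-yl)-1,2,3,3a,4,5,8,8a-octahydroazulen-4-yl 4-methoxybenzoate | COc1ccc(C(=O)O[C@H]2CC(C)=CC[C@@]3(C)CC[C@@](O)(C(C)C)[C@H]23)cc1 | intermediate
15 | N-hydroxyphthalimide | O=C1c2ccccc2C(=O)N1O | starting material
16 | (3R,3aS,4S,8R,8aS)-8-[(1,3-dioxoisoindolin-2-yl)oxy]-3-hydroxy-6,8a-dimethyl-3-(propan-2-yl)-1,2,3,3a,4,5,8,8a-octahydroazulen-4-yl 4-methoxybenzoate | COc1ccc(C(=O)O[C@H]2CC(C)=C[C@@H](ON4C(=O)c5ccccc5C4=O)[C@@]3(C)CC[C@@](O)(C(C)C)[C@H]23)cc1 | intermediate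
17 | (3R,3aS,4S,8R,8aS)-3,8-dihydroxy-6,8a-dimethyl-3-(propan-2-yl)-1,2,3,3a,4,5,8,8a-octahydroazulen-4-yl 4-methoxybenzoate | COc1ccc(C(=O)O[C@H]2CC(C)=C[C@@H](O)[C@@]3(C)CC[C@@](O)(C(C)C)[C@H]23)cc1 | target

## Step count and risks

Total steps: 7. Longest linear sequence: 6 (steps 1, 3, 4, 5, 6, 7); step 2 is a one-step side branch.

**Step 7 (the proposed new C–H hydroxylation).** The risks are hydrogen abstraction at the C14 methyl or C7, N-oxyl addition to the alkene, and coupling at the tertiary terminus C8. The fallback uses known chemistry and sets out from 14. A Kharasch–Sosnovsky allylic acyloxylation (CuBr 10 mol%, tert-butyl peracetate, PhH/MeCN, 75 °C) is used; on 5-ene steroids this enters the ring methylene next to the unsubstituted alkene carbon from the face opposite the angular methyl. It gives the 10α-acetate F4. The acetate is then removed in the presence of the hindered, electron-rich aryl ester with guanidine/guanidinium nitrate in MeOH at 0 °C, which comes back to the route at 17.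

**Step 3 (conjugate addition and aldol in one flask).** The risks are modest facial selectivity (allyl against methyl), a modest anti/syn ratio, and isomerisation or enolisation of aldehyde 6 by aluminium species. The fallback sets out from 4 and runs the same conjugate addition, but quenches enolate 8 with TMSOTf at −78 °C to give the isolable silyl enol ether F1, on which the enantiomeric purity can be checked. MeLi (THF, 0 °C) then releases the regiodefined lithium enolate F2, which is added to 6 at −78 °C (MgBr2 optional) through a closed transition state. This separates the two events, keeps Lewis-acidic aluminium out of the aldol, and comes back to the route at 9.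

**Step 5 (isopropyl addition).** The risk is that a bulky secondary Grignard reagent on a hindered, enolisable β-hydroxy ketone gives enolisation, retro-aldol or β-hydride reduction. The fallback sets out from 10 and adds the smaller, non-reducing isopropenylmagnesium bromide (LaCl3·2LiCl, THF, 0 °C) to give the isopropenyl carbinol F3. The 1,1-disubstituted alkene is then hydrogenated selectively over the trisubstituted ring alkene (H2 1 atm, RhCl(PPh3)3, PhH), which comes back to the route at 12.

## Further compounds

F1 | step 3 | trimethyl{[(3R)-3-methyl-3-(prop-2-en-1-yl)cyclopent-1-en-1-yl]oxy}silane | C=CC[C@@]1(C)CCC(O[Si](C)(C)C)=C1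
F2 | step 3 | lithium (3R)-3-methyl-3-(prop-2-en-1-yl)cyclopent-1-en-1-olate | C=CC[C@@]1(C)CCC(O[Li])=C1
F3 | step 5 | (3S,3aS,4S,8aR)-6,8a-dimethyl-3-(prop-1-en-2-yl)-1,2,3,3a,4,5,8,8a-octahydroazulene-3,4-diol | O[C@H]1CC(C)=CC[C@@]2(C)CC[C@@](O)(C(C)=C)[C@H]12
F4 | step 7 | (3R,3aS,4S,8R,8aS)-8-acetoxy-3-hydroxy-6,8a-dimethyl-3-(propan-2-yl)-1,2,3,3a,4,5,8,8a-octahydroazulen-4-yl 4-methoxybenzoate | COc1ccc(C(=O)O[C@H]2CC(C)=C[C@@H](OC(C)=O)[C@@]3(C)CC[C@@](O)(C(C)C)[C@H]23)cc1
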